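**Retrosynthetic overview**

1. Target 21 ← quinone 20 (Na2S2O4) ← 4-methoxyphenol 19 (PhI(OAc)2, H2O); the free hydroquinone is unveiled last.
2. Ring B (the benzene ring) is formed last, in one step, from alkyne 13, carbene complex 17 and one of its CO ligands (Dötz benzannulation). The bonds made are C5'–C6' (carbene carbon to alkyne CH), C1'–C2' (furyl-bearing alkyne carbon to CO carbon) and C2'–C3' (CO carbon to vinyl CH2).
3. Feature used: ring B carries one carbon substituent only, furan C5 of ring A on C1', with OH on the neighbouring C2', the second oxygen on C5' para to that OH, and H on C3', C4' and C6'. This is the 2-substituted 4-alkoxyphenol pattern given by a terminal alkyne, an unsubstituted vinyl(methoxy)carbene and CO.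
4. 13 ← bromofuran 4 + Weinreb amide 6 (bromine–lithium exchange, acylation), CBS reduction for the (S) centre, Steglich esterification with 11, desilylation. 4 ← 4-bromofuran-2-carbaldehyde 1 (Ohira–Bestmann, silylation); ring A is bought.
5. 17 ← Cr(CO)6 14 + CH2=CHMgBr 15 + Me3OBF4.

Key step: step 9

Remark: CIP analysis of the given SMILES (O > furyl C > CH2 > H) gives (S) at the carbinol carbon, and this enantiomer is the one made.
Remark: the η6-arene–Cr(CO)3 complex 18 has no plain SMILES form and is written as the arene plus a Cr(CO)3 fragment.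

**Route**

Step 1
Reactants: 1 4-bromofuran-2-carbaldehyde
Product: 2 4-bromo-2-ethynylfuran
Conditions: dimethyl (1-diazo-2-oxopropyl)phosphonate, K2CO3, MeOH, 0 °C to rt; product kept as a concentrated pentane solution
Reagents that add atoms: dimethyl (1-diazo-2-oxopropyl)phosphonate, COP(=O)(OC)C(=[N+]=[N-])C(C)=O
Why: Seyferth–Gilbert homologation in its Ohira–Bestmann form, in which methoxide releases the diazomethylphosphonate anion that adds to the aldehyde, expels dimethyl phosphate and loses N2 with a 1,2-hydrogen shift to the terminal alkyne, under conditions that leave the furyl bromide alone.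

Step 2
Reactants: 2 4-bromo-2-ethynylfuran
Product: 4 4-bromo-2-[(triisopropylsilyl)ethynyl]furan, via lithium acetylide 3 (not isolated)
Conditions: LiN(SiMe3)2, THF, −78 °C; then i-Pr3SiOTf, −78 to 0 °C
Reagents that add atoms: triisopropylsilyl trifluoromethanesulfonate, CC(C)[Si](OS(=O)(=O)C(F)(F)F)(C(C)C)C(C)C
Why: Acetylide formation and C-silylation, in which the alkyne C–H is by far the most acidic site, the amide base does not undergo bromine–lithium exchange, and the bulky silyl group shields the alkyne from n-BuLi in step 4 and from the borane in step 5.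

Step 3
Reactants: 5 4-methylpent-3-enoic acid
Product: 6 N-methoxy-N,4-dimethylpent-3-enamide
Conditions: MeNH(OMe)·HCl, EDC·HCl, N-methylmorpholine, CH2Cl2, 0 °C to rt
Reagents that add atoms: N,O-dimethylhydroxylamine hydrochloride, CNOC.Cl
Why: Carbodiimide amide coupling to the Weinreb amide under nearly neutral conditions that should not move the β,γ-double bond into conjugation.

Step 4
Reactants: 4 4-bromo-2-[(triisopropylsilyl)ethynyl]furan; 6 N-methoxy-N,4-dimethylpent-3-enamide
Product: 9 4-methyl-1-{5-[(triisopropylsilyl)ethynyl]furan-3-yl}pent-3-en-1-one, via furan-3-yllithium 7 (not isolated), via tetrahedral lithium adduct 8 (not isolated)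
Conditions: n-BuLi, THF, −78 °C; then 6, −78 °C; aq. NH4Cl, −78 °C to rt
Reagents that add atoms: none
Why: Bromine–lithium exchange at −78 °C gives the furan-3-yllithium without migration of lithium to the α-position, and its addition to the Weinreb amide stops at the chelated adduct 8 (Weinreb ketone synthesis), so that a cold buffered quench should release the β,γ-unsaturated ketone without over-addition.

Step 5
Reactants: 9 4-methyl-1-{5-[(triisopropylsilyl)ethynyl]furan-3-yl}pent-3-en-1-one
Product: 10 (S)-4-methyl-1-{5-[(triisopropylsilyl)ethynyl]furan-3-yl}pent-3-en-1-ol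
Conditions: (R)-2-methyl-CBS-oxazaborolidine (0.2 equiv), catecholborane, toluene, −78 °C; then MeOH, aq. NaOH wash
Reagents that add atoms: none
Why: Corey–Bakshi–Shibata reduction, in which the ketone binds the (R)-oxazaborolidine with the furyl group as the large substituent and hydride is delivered to the face that gives the (S)-alcohol (the mirror image of the (S)-catalyst/aryl alkyl ketone to (R)-alcohol case), while catecholborane at −78 °C should not hydroborate the alkene or the silylalkyne.

Step 6
Reactants: 10 (S)-4-methyl-1-{5-[(triisopropylsilyl)ethynyl]furan-3-yl}pent-3-en-1-ol; 11 3-methylbut-2-enoic acid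
Product: 12 (S)-4-methyl-1-{5-[(triisopropylsilyl)ethynyl]furan-3-yl}pent-3-en-1-yl 3-methylbut-2-enoate
Conditions: DCC, DMAP (cat.), CH2Cl2, 0 °C to rt
Reagents that add atoms: none
Why: Steglich esterification acylates the oxygen without touching the C–O bond of the stereocentre, and the acid/carbodiimide method avoids the vinylketene pathway by which the acid chloride with amine bases gives the deconjugated ester.

Step 7
Reactants: 12 (S)-4-methyl-1-{5-[(triisopropylsilyl)ethynyl]furan-3-yl}pent-3-en-1-yl 3-methylbut-2-enoate
Product: 13 (S)-1-(5-ethynylfuran-3-yl)-4-methylpent-3-en-1-yl 3-methylbut-2-enoate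
Conditions: Bu4NF, AcOH (1:1), THF, 0 °C
Reagents that add atoms: none
Why: Fluoride-induced protodesilylation of an alkynylsilane, buffered with acetic acid so that the ester and the furylic stereocentre meet no strong base.

Step 8
Reactants: 14 chromium hexacarbonyl Cr(CO)6; 15 vinylmagnesium bromide CH2=CHMgBr
Product: 17 pentacarbonyl[methoxy(vinyl)carbene]chromium (CO)5Cr=C(OMe)CH=CH2, via bromomagnesium acylchromate 16 (not isolated)
Conditions: THF, 0 °C to rt; then Me3OBF4, CH2Cl2, −20 to 0 °C; cold pentane filtration through silica, used at once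
Reagents that add atoms: trimethyloxonium tetrafluoroborate, C[O+](C)C.F[B-](F)(F)F
Why: Fischer carbene synthesis, in which the vinyl Grignard reagent adds to a CO ligand to give the acylchromate and the hard oxonium salt methylates its oxygen, with the product kept cold and dilute because the unsubstituted vinyl complex polymerises on storage.

Step 9
Reactants: 13 (S)-1-(5-ethynylfuran-3-yl)-4-methylpent-3-en-1-yl 3-methylbut-2-enoate; 17 pentacarbonyl[methoxy(vinyl)carbene]chromium
Product: 19 (S)-1-[5-(2-hydroxy-5-methoxyphenyl)furan-3-yl]-4-methylpent-3-en-1-yl 3-methylbut-2-enoate, via tricarbonylchromium arene complex 18 (not isolated)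
Conditions: 17 (1.5 equiv), THF (0.05 M), 45–50 °C, Ar; then air, Et2O, rt
Reagents that add atoms: none
Why: Loss of one CO from 17 lets the terminal alkyne of 13 insert into the Cr=C bond to give a chromium dienylcarbene, CO insertion turns this into a chromium-bound dienylketene, and 6π electrocyclisation followed by tautomerisation gives the phenol, held first as its Cr(CO)3 complex 18 and released by air. This is the Dötz benzannulation of an alkenyl(methoxy)carbene chromium complex with an aryl-type terminal alkyne, a known reaction class applied here to a new alkyne. Ring B is closed by the 6π electrocyclic closure of the dienylketene, which joins the CO-derived carbon C2' to the vinyl terminus C3' after the two intermolecular bonds C5'–C6' and C1'–C2' are in place. No stereocentre is formed, and the (S) centre on the side chain of ring A is neither enolisable nor close to the metal, so it should be carried through unchanged. The step needs regioselective insertion, which the size difference between the furyl group and H on the alkyne secures by placing the furyl-bearing carbon next to the CO-derived carbon (OH ortho to the furan, OMe para to OH), and it needs six-ring over five-ring annulation, which an alkenyl carbene in THF at low concentration favours. It also needs the carbene to engage only the alkyne, which should hold because the trisubstituted alkenes, the β,β-disubstituted enoate and the furan do not compete with a terminal alkyne at 45–50 °C.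

Step 10
Reactants: 19 (S)-1-[5-(2-hydroxy-5-methoxyphenyl)furan-3-yl]-4-methylpent-3-en-1-yl 3-methylbut-2-enoate
Product: 20 (S)-1-[5-(3,6-dioxocyclohexa-1,4-dien-1-yl)furan-3-yl]-4-methylpent-3-en-1-yl 3-methylbut-2-enoate
Conditions: PhI(OAc)2, MeCN/H2O, 0 °C
Reagents that add atoms: water, O
Why: Oxidative demethylation of a 4-methoxyphenol by a hypervalent iodine reagent, in which ligand exchange at the phenol oxygen, two-electron oxidation, addition of water at the methoxy-bearing carbon and loss of methanol give the quinone, and the need for a free OH should keep the oxidant away from the furan and the alkenes.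

Step 11
Reactants: 20 (S)-1-[5-(3,6-dioxocyclohexa-1,4-dien-1-yl)furan-3-yl]-4-methylpent-3-en-1-yl 3-methylbut-2-enoate
Product: 21 (S)-1-[5-(2,5-dihydroxyphenyl)furan-3-yl]-4-methylpent-3-en-1-yl 3-methylbut-2-enoate
Conditions: Na2S2O4, EtOAc/H2O, rt, Ar; isolated and stored under Ar
Reagents that add atoms: none
Why: Dithionite reduction of a 1,4-benzoquinone to the hydroquinone in a two-phase system is fast at room temperature and should leave the ester, the alkenes and the furan untouched.

**Compound list**

1 | 4-bromofuran-2-carbaldehyde | O=Cc1cc(Br)co1 | starting material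
2 | 4-bromo-2-ethynylfuran | C#Cc1cc(Br)co1 | intermediate
3 | lithium (4-bromofuran-2-yl)acetylide (formed in the flask, step 2) | [Li]C#Cc1cc(Br)co1 | intermediate
4 | 4-bromo-2-[(triisopropylsilyl)ethynyl]furan | CC(C)[Si](C#Cc1cc(Br)co1)(C(C)C)C(C)C | intermediate
5 | 4-methylpent-3-enoic acid | CC(C)=CCC(=O)O | starting material
6 | N-methoxy-N,4-dimethylpent-3-enamide | CC(C)=CCC(=O)N(C)OC | intermediate
7 | {5-[(triisopropylsilyl)ethynyl]furan-3-yl}lithium (formed in the flask, step 4) | [Li]c1coc(C#C[Si](C(C)C)(C(C)C)C(C)C)c1 | intermediate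
8 | lithium 1-[methoxy(methyl)amino]-4-methyl-1-{5-[(triisopropylsilyl)ethynyl]furan-3-yl}pent-3-en-1-olate (formed in the flask, step 4) | CC(C)=CCC(O[Li])(N(C)OC)c1coc(C#C[Si](C(C)C)(C(C)C)C(C)C)c1 | intermediate
9 | 4-methyl-1-{5-[(triisopropylsilyl)ethynyl]furan-3-yl}pent-3-en-1-one | CC(C)=CCC(=O)c1coc(C#C[Si](C(C)C)(C(C)C)C(C)C)c1 | intermediate
10 | (S)-4-methyl-1-{5-[(triisopropylsilyl)ethynyl]furan-3-yl}pent-3-en-1-ol | CC(C)=CC[C@H](O)c1coc(C#C[Si](C(C)C)(C(C)C)C(C)C)c1 | intermediate
11 | 3-methylbut-2-enoic acid | CC(C)=CC(=O)O | starting material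
12 | (S)-4-methyl-1-{5-[(triisopropylsilyl)ethynyl]furan-3-yl}pent-3-en-1-yl 3-methylbut-2-enoate | CC(C)=CC[C@H](OC(=O)C=C(C)C)c1coc(C#C[Si](C(C)C)(C(C)C)C(C)C)c1 | intermediate
13 | (S)-1-(5-ethynylfuran-3-yl)-4-methylpent-3-en-1-yl 3-methylbut-2-enoate | CC(C)=CC[C@H](OC(=O)C=C(C)C)c1coc(C#C)c1 | intermediate
14 | chromium hexacarbonyl, Cr(CO)6 | O=C=[Cr](=C=O)(=C=O)(=C=O)(=C=O)=C=O | starting material
15 | vinylmagnesium bromide, CH2=CHMgBr | C=C[Mg]Br | starting material
16 | bromomagnesium pentacarbonyl(acryloyl)chromate (formed in the flask, step 8) | C=CC(O[Mg]Br)=[Cr](=C=O)(=C=O)(=C=O)(=C=O)=C=O | intermediate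
17 | pentacarbonyl[methoxy(vinyl)carbene]chromium, (CO)5Cr=C(OMe)CH=CH2 | COC(C=C)=[Cr](=C=O)(=C=O)(=C=O)(=C=O)=C=O | intermediate
18 | η6-tricarbonylchromium complex of 19, chromium on ring B (formed in the flask, step 9) | CC(C)=CC[C@H](OC(=O)C=C(C)C)c1coc(-c2cc(OC)ccc2O)c1.O=C=[Cr](=C=O)=C=O | intermediate
19 | (S)-1-[5-(2-hydroxy-5-methoxyphenyl)furan-3-yl]-4-methylpent-3-en-1-yl 3-methylbut-2-enoate | CC(C)=CC[C@H](OC(=O)C=C(C)C)c1coc(-c2cc(OC)ccc2O)c1 | intermediate
20 | (S)-1-[5-(3,6-dioxocyclohexa-1,4-dien-1-yl)furan-3-yl]-4-methylpent-3-en-1-yl 3-methylbut-2-enoate | CC(C)=CC[C@H](OC(=O)C=C(C)C)c1coc(C2=CC(=O)C=CC2=O)c1 | intermediate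
21 | (S)-1-[5-(2,5-dihydroxyphenyl)furan-3-yl]-4-methylpent-3-en-1-yl 3-methylbut-2-enoate | CC(C)=CC[C@H](OC(=O)C=C(C)C)c1coc(-c2cc(O)ccc2O)c1 | target

**Step count**

Total: 11 steps. Longest linear sequence: 9 steps (steps 1, 2, 4, 5, 6, 7, 9, 10, 11 from 1).

**Steps most likely to fail**

Step 9 (key step). The unsubstituted vinyl carbene may break down or polymerise before the alkyne inserts. The terminal alkyne may be oligomerised by the carbene complex. The dienylcarbene may be diverted to five-membered-ring or two-alkyne products. The fallback forms the aryl–furan bond by cross-coupling instead of building ring B. It sets out from Weinreb amide 6 and comes back at 19.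
- Bromine–lithium exchange on 3-bromofuran (n-BuLi, THF, −78 °C) and acylation with 6 should give 1-(furan-3-yl)-4-methylpent-3-en-1-one F1.
- Reduction under the conditions of step 5 should give (S)-1-(furan-3-yl)-4-methylpent-3-en-1-ol F2.
- Esterification with 11 as in step 6 should give (S)-1-(furan-3-yl)-4-methylpent-3-en-1-yl 3-methylbut-2-enoate F3.
- C–H borylation ([Ir(OMe)(cod)]2, 4,4'-di-tert-butyl-2,2'-bipyridine, B2pin2, hexane, rt) at the α-position remote from the branched substituent should give (S)-4-methyl-1-[5-(4,4,5,5-tetramethyl-1,3,2-dioxaborolan-2-yl)furan-3-yl]pent-3-en-1-yl 3-methylbut-2-enoate F4.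
- Suzuki–Miyaura coupling of F4 with 2-bromo-4-methoxyphenol (Pd(OAc)2, SPhos, K3PO4, THF/H2O, 40 °C) should give 19.

Step 8. The unsubstituted vinyl carbene complex may polymerise during methylation and concentration, and the Grignard reagent may add poorly to Cr(CO)6. The fallback puts a trimethylsilyl group on the vinyl terminus as a traceless stabiliser. It sets out from 14 and 13 and comes back at 19.
- (E)-(2-Bromovinyl)trimethylsilane is lithiated (t-BuLi, Et2O, −78 °C), added to 14 and methylated with Me3OBF4 to give pentacarbonyl{methoxy[(E)-2-(trimethylsilyl)vinyl]carbene}chromium F5.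
- Benzannulation of F5 with 13 under the conditions of step 9 should end with a 1,3-shift of silicon from carbon to oxygen in the cyclohexadienone, giving after air work-up (S)-1-{5-[5-methoxy-2-(trimethylsilyloxy)phenyl]furan-3-yl}-4-methylpent-3-en-1-yl 3-methylbut-2-enoate F6.
- Methanolysis of the aryl silyl ether (citric acid, MeOH, 0 °C) should give 19.

Step 4. The furyllithium may take a proton from the doubly activated CH2 of 6 instead of adding, and the β,γ-double bond of ketone 9 may move into conjugation on work-up, which would also spoil step 5. The fallback sets the stereocentre by C–C bond formation and avoids the ketone. It sets out from bromide 4 and comes back at alcohol 10.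
- 7, generated as in step 4, is quenched with DMF to give 5-[(triisopropylsilyl)ethynyl]furan-3-carbaldehyde F7.
- Brown allylation (B-allyldiisopinocampheylborane from (−)-B-methoxydiisopinocampheylborane of the (+)-α-pinene series and CH2=CHCH2MgBr, Et2O, −78 °C; then NaOH, H2O2) should give (S)-1-{5-[(triisopropylsilyl)ethynyl]furan-3-yl}but-3-en-1-ol F8, by analogy with the (S)-alcohols this reagent gives from aryl aldehydes.
- Cross-metathesis of F8 in 2-methyl-2-butene with second-generation Grubbs catalyst, (H2IMes)(PCy3)Cl2Ru=CHPh, should give 10.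

**Further compounds**

F1 | step 9 | 1-(furan-3-yl)-4-methylpent-3-en-1-one | CC(C)=CCC(=O)c1ccoc1
F2 | step 9 | (S)-1-(furan-3-yl)-4-methylpent-3-en-1-ol | CC(C)=CC[C@H](O)c1ccoc1
F3 | step 9 | (S)-1-(furan-3-yl)-4-methylpent-3-en-1-yl 3-methylbut-2-enoate | CC(C)=CC[C@H](OC(=O)C=C(C)C)c1ccoc1
F4 | step 9 | (S)-4-methyl-1-[5-(4,4,5,5-tetramethyl-1,3,2-dioxaborolan-2-yl)furan-3-yl]pent-3-en-1-yl 3-methylbut-2-enoate | CC(C)=CC[C@H](OC(=O)C=C(C)C)c1coc(B2OC(C)(C)C(C)(C)O2)c1
F5 | step 8 | pentacarbonyl{methoxy[(E)-2-(trimethylsilyl)vinyl]carbene}chromium | C[Si](C)(C)/C=C/C(OC)=[Cr](=C=O)(=C=O)(=C=O)(=C=O)=C=O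
F6 | step 8 | (S)-1-{5-[5-methoxy-2-(trimethylsilyloxy)phenyl]furan-3-yl}-4-methylpent-3-en-1-yl 3-methylbut-2-enoate | CC(C)=CC[C@H](OC(=O)C=C(C)C)c1coc(-c2cc(OC)ccc2O[Si](C)(C)C)c1
F7 | step 4 | 5-[(triisopropylsilyl)ethynyl]furan-3-carbaldehyde | O=Cc1coc(C#C[Si](C(C)C)(C(C)C)C(C)C)c1
F8 | step 4 | (S)-1-{5-[(triisopropylsilyl)ethynyl]furan-3-yl}but-3-en-1-ol | C=CC[C@H](O)c1coc(C#C[Si](C(C)C)(C(C)C)C(C)C)c1
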